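**Retrosynthetic overview**
1. Feature: the furan (O, C13–C16) shares its C2–C3 bond (C16–C13) with the seven-membered ketone ring C. Furan C2 (C16) sits on the ring B methine C1 and furan C3 (C13) on the ketone carbon C12. An oxazol-2-yl group on C1 and a CH2–CO–C≡CH arm on C9 therefore hold every atom of both rings.
2. Last skeletal event: an intramolecular oxazole/ynone Diels–Alder reaction with loss of MeCN makes C16–C13 and C14–C15 and closes ring C and the furan together (36 → 38).
3. Before that: the lactone ring comes from oxidative lactonisation of the C18/C19 diol, and the C2–OH from allylic oxidation and Luche reduction.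
4. Rings A and B form together in an intramolecular Diels–Alder reaction of an (E)-2-vinyloxazole (C1=C10) with an open-chain diene C2=C3–C4=C5 that holds the tether outside and C19 inside. A 3-vinylbutenolide would hold the tether inside and could give only the cis-decalin.
5. C7–C9 are set on a γ-butyrolactone template (crotylboration, two enolate alkylations), and the diene comes from butynediol by anti-carbomagnesiation. Ring order: A+B, lactone, then C+furan.

Key step: step 22

Remark: clerodane-type locants are used. Ring A = C5–C10 (acetoxycyclohexane); ring B = C1–C5, C10 (cyclohexene); ring C = C1, C10, C9, C11, C12, C13, C16; lactone = C4, C5, C19, O, C18; furan = C13–C16 + O; C17 = 8-Me; C20 = 9-Me. α is the decalin face that carries C19. The target is 1β-C16, 2α-OH, 7β-OAc, 8α-Me, 9α-Me, 10β-H. TBS = t-BuMe2Si, TIPS = i-Pr3Si.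
Assumption: (R)-TRIP is taken to direct crotyl transfer to the Re face of aldehyde 8; if the sense is the reverse, the (S)-acid is used and nothing else changes.

Step 1
Reactants: 1 but-2-yne-1,4-diol; 2 vinylmagnesium chloride
Product: 4 (2Z)-2-ethenyl-3-iodobut-2-ene-1,4-diol, via alkenylmagnesium chelate 3 (not isolated)
Conditions: 2 (5 equiv), THF–toluene, reflux; then I2, –78 °C to rt
Reagents that add atoms: vinylmagnesium chloride (2), C=C[Mg]Cl; iodine, II
Why: Alkoxide-directed anti-carbomagnesiation of a propargylic alcohol: vinyl goes to the alkyne carbon next to the chelating alkoxide and magnesium ends trans to it in a five-membered chelate, the symmetric diol leaves no regiochemical choice, the second oxygen is a magnesium alkoxide and too poor a leaving group for allene formation, and iodinolysis goes with retention, so that I and vinyl end up trans.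

Step 2
Reactants: 4 (2Z)-2-ethenyl-3-iodobut-2-ene-1,4-diol
Product: 5 (2Z)-1,4-bis(TBS-oxy)-2-ethenyl-3-iodobut-2-ene
Conditions: TBSCl, imidazole, DMF, rt
Reagents that add atoms: tert-butyldimethylsilyl chloride, CC(C)(C)[Si](C)(C)Cl
Why: Routine imidazole-promoted silylation of two primary allylic alcohols, giving ethers that last until step 18.

Step 3
Reactants: 5 bis-TBS alkenyl iodide; 6 ethyl (bromozincio)acetate (Reformatsky reagent)
Product: 7 ethyl (3E)-3,4-bis(TBS-oxymethyl)hexa-3,5-dienoate
Conditions: 6 (1.5 equiv), Pd(P(t-Bu)3)2 (5 mol %), THF, rt to 50 °C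
Reagents that add atoms: ethyl (bromozincio)acetate (6), CCOC(=O)C[Zn]Br
Why: Negishi-type cross-coupling of a Reformatsky reagent with an alkenyl iodide, which keeps the alkene geometry (the new CH2CO2Et arm, C6, stays trans to the vinyl group) and needs no base that could move the β,γ-double bond into conjugation.

Step 4
Reactants: 7 dienoate
Product: 8 (3E)-3,4-bis(TBS-oxymethyl)hexa-3,5-dienal
Conditions: i-Bu2AlH (1.05 equiv), CH2Cl2, –78 °C; aq potassium sodium tartrate
Reagents that add atoms: none
Why: Partial ester reduction: the aluminium hemiacetal is stable at –78 °C and collapses to the aldehyde only on the near-neutral work-up, so that neither over-reduction nor conjugation of the β,γ-unsaturated aldehyde should intervene (8 is used at once).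

Step 5
Reactants: 8 dienal; 9 (Z)-crotylboronic acid pinacol ester
Product: 10 (3S,4S,6E)-6,7-bis(TBS-oxymethyl)-3-methylnona-1,6,8-trien-4-ol (7S,8S in route locants)
Conditions: 9 (1.3 equiv), (R)-TRIP [(R)-3,3′-bis(2,4,6-triisopropylphenyl)-BINOL hydrogen phosphate] (5 mol %), toluene, –30 °C; H2O
Reagents that add atoms: (Z)-crotylboronic acid pinacol ester (9), C/C=C\CB1OC(C)(C)C(C)(C)O1
Why: Chiral phosphoric acid-catalysed crotylboration through a closed chair transition state: the (Z)-crotyl geometry becomes the syn C7-OH/C8-Me relationship and the catalyst directs attack to the Re face of 8, which sets 7S and 8S.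

Step 6
Reactants: 10 syn homoallylic alcohol
Product: 12 (3S,4S,6E)-6,7-bis(TBS-oxymethyl)-3-methylnona-6,8-diene-1,4-diol, via bis(9-BBN) adduct 11 (not isolated)
Conditions: 9-BBN-H (2.2 equiv), THF, 0 °C to rt; then NaOH, H2O2, 0 °C
Reagents that add atoms: hydrogen peroxide, OO
Why: Anti-Markovnikov hydroboration–oxidation in which 9-BBN-H picks the isolated monosubstituted alkene, since a conjugated diene whose vinyl group hangs on a fully substituted carbon reacts far more slowly; no stereocentre is touched.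

Step 7
Reactants: 12 1,4-diol
Product: 14 (4S,5S)-5-[(2E)-2,3-bis(TBS-oxymethyl)penta-2,4-dienyl]-4-methyloxolan-2-one (cis), via lactol 13 (not isolated)
Conditions: TEMPO (0.2 equiv), PhI(OAc)2 (2.5 equiv), CH2Cl2, rt
Reagents that add atoms: none
Why: TEMPO/PhI(OAc)2 oxidative lactonisation: the primary alcohol is oxidised first, the aldehyde closes onto the C7 hydroxyl to lactol 13 and this is oxidised again, which freezes the syn pair as the cis-4,5-disubstituted γ-lactone.

Step 8
Reactants: 14 cis-lactone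
Product: 16 (3S,4S,5S)-3,4-dimethyl lactone, via lithium enolate 15 (not isolated)
Conditions: LiN(i-Pr)2 (1.1 equiv), THF, –78 °C; MeI
Reagents that add atoms: iodomethane, CI
Why: Kinetic lactone enolate alkylation; the methyl group enters mainly trans to the C8 methyl group, but this centre is flattened again in step 9, so that its configuration does not matter.

Step 9
Reactants: 16 3,4-dimethyl lactone; 17 tert-butyl(2-iodoethoxy)dimethylsilane
Product: 19 (3S,4S,5S)-3-[2-(TBS-oxy)ethyl]-3,4-dimethyl lactone (C9 quaternary), via lithium enolate 18 (not isolated)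
Conditions: LiN(i-Pr)2 (1.2 equiv), THF–DMPU, –78 °C; 17, –78 to –20 °C
Reagents that add atoms: tert-butyl(2-iodoethoxy)dimethylsilane (17), CC(C)(C)[Si](C)(C)OCCI
Why: Second lactone enolate alkylation: the planar enolate 18 carries the C8 methyl group and the C7 side chain on the same face and is attacked by the primary iodide from the other face, which sets the quaternary C9 with the C11 arm trans and C20 cis to C17 (hence methyl first, arm second).

Step 10
Reactants: 19 quaternary lactone
Product: 20 lactol (oxolan-2-ol; anomer mixture)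
Conditions: i-Bu2AlH (1.2 equiv), CH2Cl2, –78 °C; aq potassium sodium tartrate
Reagents that add atoms: none
Why: Half-reduction of a γ-lactone stops at the lactol because the aluminium acetal next to the quaternary carbon does not open at –78 °C; silyl ethers and diene are inert.

Step 11
Reactants: 21 2,4-dimethyl-1,3-oxazole
Product: 23 diethyl [(4-methyl-1,3-oxazol-2-yl)methyl]phosphonate, via 2-(lithiomethyl)oxazole 22 (not isolated)
Conditions: LiN(i-Pr)2 (2.1 equiv), Et2NH (0.2 equiv), THF, –78 °C; ClP(O)(OEt)2, –78 to 0 °C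
Reagents that add atoms: diethyl chlorophosphate, CCOP(=O)(Cl)OCC
Why: Lateral lithiation of the 2-methyl group (the secondary amine lets any C5-lithio species equilibrate to the more stable 2-lithiomethyl form 22) followed by phosphorylation; the second equivalent of base takes up the more acidic product.

Step 12
Reactants: 20 lactol; 23 oxazolylmethyl phosphonate
Product: 25 (7S,8S,9R)-(E)-2-vinyloxazole trienol (free C7-OH), via lithiated phosphonate 24 (not isolated)
Conditions: 23 (3 equiv), LiN(SiMe3)2 (3 equiv), THF, –78 °C; then 20, –78 to 40 °C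
Reagents that add atoms: phosphonate 23, CCOP(=O)(Cc1nc(C)co1)OCC
Why: Horner–Wadsworth–Emmons olefination of the open hydroxy aldehyde form of the lactol with a heteroaryl-stabilised phosphonate anion, which gives the (E)-alkene; the weakly accepting vinyloxazole next to a quaternary carbon should not suffer oxa-Michael closure by the freed C7 alkoxide.

Step 13
Reactants: 25 trienol
Product: 26 C7 acetate of 25
Conditions: Ac2O, DMAP (cat.), pyridine, rt
Reagents that add atoms: acetic anhydride, CC(=O)OC(C)=O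
Why: DMAP-catalysed acetylation of the only free hydroxyl installs the C7 acetate of the target.

Step 14
Reactants: 26 tetraene acetate
Product: 27 trans-decalin (1β-oxazolyl; 5α-CH2OTBS; 10β-H; C3=C4)
Conditions: BHT (cat.), toluene (0.01 M), sealed tube, 170 °C
Reagents that add atoms: none
Why: Type 1 intramolecular Diels–Alder reaction of a 1,7,9-decatriene: because the tether leaves C5 from the outside (E) position and C19 sits inside, the chair-like transition state with tether exo and oxazole endo is open and gives the trans-decalin with H-10 and the oxazolyl group β and C19 α, the (E)-alkene fixes H-1/H-10 trans, and the face is chosen by the equatorial C7-OAc and C8-Me groups of the tether.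

Step 15
Reactants: 27 trans-decalin
Product: 28 C2 enone (C2=O; C3=C4)
Conditions: Rh2(cap)4 (cap = caprolactamate, 1 mol %), t-BuOOH (5 equiv), K2CO3 (0.5 equiv), CH2Cl2, rt
Reagents that add atoms: tert-butyl hydroperoxide, CC(C)(C)OO
Why: Dirhodium caprolactamate/t-BuOOH allylic oxidation (peroxyl radical chain): C2 is the only ring methylene allylic to the sole alkene (C5 is quaternary), so that the C2 enone should form, and C1, now epimerisable, already holds its stable equatorial configuration.

Step 16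
Reactants: 28 enone
Product: 29 2α-allylic alcohol
Conditions: NaBH4, CeCl3·7H2O, MeOH, –78 °C
Reagents that add atoms: none
Why: Luche reduction: 1,2-selective axial hydride delivery to the cyclohexenone from the β face gives the pseudo-equatorial 2α-alcohol trans to the equatorial oxazolyl group, and the acetate survives at –78 °C.

Step 17
Reactants: 29 allylic alcohol
Product: 30 2α-TIPS ether
Conditions: TIPSOTf, 2,6-lutidine, CH2Cl2, 0 °C to rt
Reagents that add atoms: triisopropylsilyl triflate, CC(C)[Si](C(C)C)(C(C)C)OS(=O)(=O)C(F)(F)F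
Why: Silyl triflate silylation of the hindered secondary alcohol; TIPS is chosen so that the three primary TBS ethers can be removed beside it.

Step 18
Reactants: 30 tetrasilyl ether
Product: 31 C12/C18/C19 triol (2α-OTIPS kept)
Conditions: HF·pyridine, pyridine, THF, 0 °C to rt
Reagents that add atoms: none
Why: Buffered HF·pyridine cleaves primary TBS ethers far faster than a hindered secondary TIPS ether, and the acetate is stable to it.

Step 19
Reactants: 31 triol
Product: 33 α,β-unsaturated γ-lactone with C12 aldehyde, via lactol aldehyde 32 (not isolated)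
Conditions: TEMPO (0.3 equiv), PhI(OAc)2 (3.3 equiv), CH2Cl2, rt
Reagents that add atoms: none
Why: TEMPO/PhI(OAc)2 oxidises the primary alcohols: the less hindered allylic C18 alcohol goes to the enal, which the neopentyl C19 hydroxyl traps as lactol 32, and this is oxidised on to the lactone with C18 as carbonyl, while the C12 alcohol stops at the aldehyde in the absence of water.

Step 20
Reactants: 33 lactone aldehyde; 34 ethynylmagnesium bromide
Product: 35 C12 propargylic alcohol (epimer mixture at C12)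
Conditions: 34 (1.3 equiv), THF, –78 °C
Reagents that add atoms: ethynylmagnesium bromide (34), C#C[Mg]Br
Why: Grignard 1,2-addition: at –78 °C the aldehyde reacts much faster than lactone or acetate, and the new carbinol centre is removed in step 21.

Step 21
Reactants: 35 propargylic alcohol
Product: 36 ynone (1β-(4-methyloxazol-2-yl); 9β-CH2COC≡CH; 2α-OTIPS)
Conditions: Dess–Martin periodinane, CH2Cl2, 0 °C to rt
Reagents that add atoms: none
Why: Dess–Martin oxidation of the propargylic alcohol under mild, nearly neutral conditions gives the ynone without touching silyl ether, acetate, lactone or oxazole.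

Step 22
Reactants: 36 ynone
Product: 38 TIPS ether of the target, via bridged cycloadduct 37 (not isolated)
Conditions: BHT (cat.), o-dichlorobenzene (0.005 M), 165 °C
Reagents that add atoms: none
Why: The 2-alkyl-4-methyloxazole serves as a donor 2-azadiene (C16=N–C(Me)=C15) and adds across the acceptor alkyne, C16 to the internal carbon C13 and C15 to the terminal carbon C14, to give the 7-oxa-2-azabicyclo[2.2.1]heptadiene 37, which loses MeCN by retro-[4+2] so that the oxygen bridge becomes the aromatic furan and the sequence cannot reverse. The closest known reaction type is the intramolecular oxazole–alkynone Diels–Alder/retro-Diels–Alder synthesis of ring-fused furans, best known for five- and six-membered carbocycles, so that a seven-membered closure lies at the long end of its scope. Ring C closes in the cycloaddition itself, as a type 1 intramolecular [4+2] over the five-atom tether C1–C10–C9–C11–C12, and the furan ring is completed by the cycloreversion. No lasting stereocentre is formed (the two bridgeheads of 37 vanish), and the neutral thermal conditions leave the seven existing centres, the acetate, the lactone and the silyl ether alone. The step needs only regio- and chemoselectivity: the tether allows only the C16–C13/C15–C14 pairing, which is also the polarity-matched one (ynone β-carbon to oxazole C5), and the two arms are equatorial on C1 and C9, peri across C10 of the rigid trans-decalin, which holds the reacting ends close while the lactone alkene cannot reach the oxazole. High dilution and BHT protect the terminal ynone from bimolecular loss.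

Step 23
Reactants: 38 TIPS ether
Product: 39 target CNP0182929.2
Conditions: HF·pyridine, THF, rt
Reagents that add atoms: none
Why: Fluoride-induced Si–O cleavage under acidic, non-basic conditions spares the acetate, the lactone and the acylfuran, and ionisation at C2 is disfavoured γ to the lactone carbonyl.

**Compound list**
1 | but-2-yne-1,4-diol | OCC#CCO | starting material
2 | vinylmagnesium chloride | C=C[Mg]Cl | starting material
3 | alkenylmagnesium chelate (vinyl and Mg trans; both oxygens as ClMg alkoxides) | Cl[Mg]/C(CO[Mg]Cl)=C(CO[Mg]Cl)/C=C | intermediate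
4 | (2Z)-2-ethenyl-3-iodobut-2-ene-1,4-diol | I/C(CO)=C(CO)/C=C | intermediate
5 | (2Z)-1,4-bis(TBS-oxy)-2-ethenyl-3-iodobut-2-ene | I/C(CO[Si](C)(C)C(C)(C)C)=C(CO[Si](C)(C)C(C)(C)C)/C=C | intermediate
6 | ethyl (bromozincio)acetate | CCOC(=O)C[Zn]Br | starting material
7 | ethyl (3E)-3,4-bis(TBS-oxymethyl)hexa-3,5-dienoate | CCOC(=O)C/C(CO[Si](C)(C)C(C)(C)C)=C(CO[Si](C)(C)C(C)(C)C)/C=C | intermediate
8 | (3E)-3,4-bis(TBS-oxymethyl)hexa-3,5-dienal | O=CC/C(CO[Si](C)(C)C(C)(C)C)=C(CO[Si](C)(C)C(C)(C)C)/C=C | intermediate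
9 | (Z)-crotylboronic acid pinacol ester | C/C=C\CB1OC(C)(C)C(C)(C)O1 | starting material
10 | (3S,4S,6E)-6,7-bis(TBS-oxymethyl)-3-methylnona-1,6,8-trien-4-ol | C=C[C@H](C)[C@@H](O)C/C(CO[Si](C)(C)C(C)(C)C)=C(CO[Si](C)(C)C(C)(C)C)/C=C | intermediate
11 | bis(9-BBN) adduct (C10–B and C7–O–B) | B1(CC[C@H](C)[C@@H](OB2C3CCCC2CCC3)C/C(CO[Si](C)(C)C(C)(C)C)=C(CO[Si](C)(C)C(C)(C)C)/C=C)C2CCCC1CCC2 | intermediate
12 | (3S,4S,6E)-6,7-bis(TBS-oxymethyl)-3-methylnona-6,8-diene-1,4-diol | OCC[C@H](C)[C@@H](O)C/C(CO[Si](C)(C)C(C)(C)C)=C(CO[Si](C)(C)C(C)(C)C)/C=C | intermediate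
13 | lactol of 14 | OC1C[C@H](C)[C@H](C/C(CO[Si](C)(C)C(C)(C)C)=C(CO[Si](C)(C)C(C)(C)C)/C=C)O1 | intermediate
14 | (4S,5S)-5-[(2E)-2,3-bis(TBS-oxymethyl)penta-2,4-dienyl]-4-methyloxolan-2-one | O=C1C[C@H](C)[C@H](C/C(CO[Si](C)(C)C(C)(C)C)=C(CO[Si](C)(C)C(C)(C)C)/C=C)O1 | intermediate
15 | lithium enolate of 14 | [Li]OC1=C[C@H](C)[C@H](C/C(CO[Si](C)(C)C(C)(C)C)=C(CO[Si](C)(C)C(C)(C)C)/C=C)O1 | intermediate
16 | (3S,4S,5S)-3,4-dimethyl analogue of 14 | O=C1[C@@H](C)[C@H](C)[C@H](C/C(CO[Si](C)(C)C(C)(C)C)=C(CO[Si](C)(C)C(C)(C)C)/C=C)O1 | intermediate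
17 | tert-butyl(2-iodoethoxy)dimethylsilane | CC(C)(C)[Si](C)(C)OCCI | starting material
18 | lithium enolate of 16 | [Li]OC1=C(C)[C@H](C)[C@H](C/C(CO[Si](C)(C)C(C)(C)C)=C(CO[Si](C)(C)C(C)(C)C)/C=C)O1 | intermediate
19 | (3S,4S,5S)-3-[2-(TBS-oxy)ethyl]-3,4-dimethyl lactone | O=C1[C@@](C)(CCO[Si](C)(C)C(C)(C)C)[C@H](C)[C@H](C/C(CO[Si](C)(C)C(C)(C)C)=C(CO[Si](C)(C)C(C)(C)C)/C=C)O1 | intermediate
20 | lactol of 19 | OC1[C@@](C)(CCO[Si](C)(C)C(C)(C)C)[C@H](C)[C@H](C/C(CO[Si](C)(C)C(C)(C)C)=C(CO[Si](C)(C)C(C)(C)C)/C=C)O1 | intermediate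
21 | 2,4-dimethyl-1,3-oxazole | Cc1nc(C)co1 | starting material
22 | 2-(lithiomethyl)-4-methyl-1,3-oxazole | [Li]Cc1nc(C)co1 | intermediate
23 | diethyl [(4-methyl-1,3-oxazol-2-yl)methyl]phosphonate | CCOP(=O)(Cc1nc(C)co1)OCC | intermediate
24 | lithiated 23 | [Li]C(c1nc(C)co1)P(=O)(OCC)OCC | intermediate
25 | (7S,8S,9R)-(E)-2-vinyloxazole trienol | Cc1coc(/C=C/[C@@](C)(CCO[Si](C)(C)C(C)(C)C)[C@H](C)[C@@H](O)C/C(CO[Si](C)(C)C(C)(C)C)=C(CO[Si](C)(C)C(C)(C)C)/C=C)n1 | intermediate
26 | C7 acetate of 25 | Cc1coc(/C=C/[C@@](C)(CCO[Si](C)(C)C(C)(C)C)[C@H](C)[C@@H](OC(C)=O)C/C(CO[Si](C)(C)C(C)(C)C)=C(CO[Si](C)(C)C(C)(C)C)/C=C)n1 | intermediate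
27 | trans-decalin, 1β-oxazolyl, C3=C4, three primary TBS ethers | CC(=O)O[C@H]1C[C@@]2(CO[Si](C)(C)C(C)(C)C)C(CO[Si](C)(C)C(C)(C)C)=CC[C@@H](c3nc(C)co3)[C@@H]2[C@@](C)(CCO[Si](C)(C)C(C)(C)C)[C@@H]1C | intermediate
28 | C2 enone | CC(=O)O[C@H]1C[C@@]2(CO[Si](C)(C)C(C)(C)C)C(CO[Si](C)(C)C(C)(C)C)=CC(=O)[C@@H](c3nc(C)co3)[C@@H]2[C@@](C)(CCO[Si](C)(C)C(C)(C)C)[C@@H]1C | intermediate
29 | 2α-allylic alcohol | CC(=O)O[C@H]1C[C@@]2(CO[Si](C)(C)C(C)(C)C)C(CO[Si](C)(C)C(C)(C)C)=C[C@H](O)[C@@H](c3nc(C)co3)[C@@H]2[C@@](C)(CCO[Si](C)(C)C(C)(C)C)[C@@H]1C | intermediate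
30 | 2α-TIPS ether | CC(=O)O[C@H]1C[C@@]2(CO[Si](C)(C)C(C)(C)C)C(CO[Si](C)(C)C(C)(C)C)=C[C@H](O[Si](C(C)C)(C(C)C)C(C)C)[C@@H](c3nc(C)co3)[C@@H]2[C@@](C)(CCO[Si](C)(C)C(C)(C)C)[C@@H]1C | intermediate
31 | C12/C18/C19 triol | CC(=O)O[C@H]1C[C@@]2(CO)C(CO)=C[C@H](O[Si](C(C)C)(C(C)C)C(C)C)[C@@H](c3nc(C)co3)[C@@H]2[C@@](C)(CCO)[C@@H]1C | intermediate
32 | C18 lactol with C12 aldehyde | CC(=O)O[C@H]1C[C@@]23COC(O)C2=C[C@H](O[Si](C(C)C)(C(C)C)C(C)C)[C@@H](c4nc(C)co4)[C@@H]3[C@@](C)(CC=O)[C@@H]1C | intermediate
33 | unsaturated γ-lactone with C12 aldehyde | CC(=O)O[C@H]1C[C@@]23COC(=O)C2=C[C@H](O[Si](C(C)C)(C(C)C)C(C)C)[C@@H](c4nc(C)co4)[C@@H]3[C@@](C)(CC=O)[C@@H]1C | intermediate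
34 | ethynylmagnesium bromide | C#C[Mg]Br | starting material
35 | C12 propargylic alcohol | CC(=O)O[C@H]1C[C@@]23COC(=O)C2=C[C@H](O[Si](C(C)C)(C(C)C)C(C)C)[C@@H](c4nc(C)co4)[C@@H]3[C@@](C)(CC(O)C#C)[C@@H]1C | intermediate
36 | oxazole ynone (key-step precursor) | CC(=O)O[C@H]1C[C@@]23COC(=O)C2=C[C@H](O[Si](C(C)C)(C(C)C)C(C)C)[C@@H](c4nc(C)co4)[C@@H]3[C@@](C)(CC(=O)C#C)[C@@H]1C | intermediate
37 | 7-oxa-2-azabicyclo[2.2.1]heptadiene cycloadduct (bridgeheads transient, not specified) | CC(=O)O[C@H]1C[C@@]23COC(=O)C2=C[C@H](O[Si](C(C)C)(C(C)C)C(C)C)[C@H]2C45OC(C=C4C(=O)C[C@@](C)([C@@H]1C)[C@@H]23)C(C)=N5 | intermediate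
38 | TIPS ether of the target (key-step product) | CC(=O)O[C@H]1C[C@@]23COC(=O)C2=C[C@H](O[Si](C(C)C)(C(C)C)C(C)C)[C@H]2c4occc4C(=O)C[C@@](C)([C@@H]1C)[C@@H]23 | intermediate
39 | CNP0182929.2 | CC(=O)O[C@H]1C[C@@]23COC(=O)C2=C[C@H](O)[C@H]2c4occc4C(=O)C[C@@](C)([C@@H]1C)[C@@H]23 | target

**Step count.** Total: 23 steps. Longest linear sequence: 22 steps (steps 1–10 and 12–23; step 11 is a one-step side branch).

**Steps most likely to fail**

Step 14.
- **Risk:** the dienophile is only weakly activated and both new bonds are made next to fully substituted carbons. At 170 °C a 1,5-hydrogen shift from the inside CH2OTBS group into the diene may compete with the wanted cycloaddition. Leakage through the tether-endo (cis-decalin) transition state may compete as well.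
- **Fallback (from 20, back at 27):** Wittig olefination of lactol 20 with Ph3P=CHCHO gives the (E)-enal alcohol F1, and acetylation gives the enal acetate F2. The enal is a far stronger dienophile. With Me2AlCl in CH2Cl2 at –78 to –20 °C its carbonyl-endo intramolecular Diels–Alder reaction should give the trans-decalin carbaldehyde F3. Pinnick oxidation leads to the carboxylic acid F4, and the mixed anhydride (i-BuOCOCl) with NH3 gives the carboxamide F5. Blümlein–Lewy condensation with chloroacetone (CaCO3, toluene, 110 °C) then builds the 4-methyloxazole and returns to 27.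

Step 22.
- **Risk:** closure of a seven-membered ring over a five-atom tether is slower than the five- and six-membered cases. Oligomerisation or conjugate addition at the unprotected terminal ynone may therefore consume 36 before it cyclises.
- **Fallback (from 33, back at 38):** the alkyne terminus is capped. Addition of (trimethylsilyl)ethynylmagnesium bromide to 33 gives the silylated propargylic alcohol F9, and Dess–Martin oxidation gives the C-silylated ynone F10. This compound tolerates longer heating (o-dichlorobenzene, 180 °C). The same cycloaddition and loss of MeCN give the 4-(trimethylsilyl)furan F11. Ipso-protodesilylation with CF3CO2H in CH2Cl2 at 0 °C, which the TIPS ether survives, returns to 38.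

Step 15.
- **Risk:** poor site selectivity of the radical oxidation, with hydrogen abstraction from the allylic CH2OTBS group (C18) or from the oxazole methyl group instead of C2.
- **Fallback (from 27, back at 28):** a polar oxygen transposition replaces the radical step. m-CPBA epoxidises the only alkene from the less hindered β face to the 3β,4β-epoxide F6. PhSeNa (from PhSeSePh and NaBH4) opens it trans-diaxially at the secondary C3 to the hydroxy selenide F7. Oxidation with H2O2 and syn elimination of the selenoxide towards C2 give the tertiary allylic alcohol F8. Babler–Dauben oxidative transposition with pyridinium chlorochromate (C5H5NH[CrO3Cl]) moves the oxygen from C4 to C2 and gives 28.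

**Further compounds**
F1 | step 14 | (E)-enal alcohol | O=C/C=C/[C@@](C)(CCO[Si](C)(C)C(C)(C)C)[C@H](C)[C@@H](O)C/C(CO[Si](C)(C)C(C)(C)C)=C(CO[Si](C)(C)C(C)(C)C)/C=C
F2 | step 14 | enal acetate | O=C/C=C/[C@@](C)(CCO[Si](C)(C)C(C)(C)C)[C@H](C)[C@@H](OC(C)=O)C/C(CO[Si](C)(C)C(C)(C)C)=C(CO[Si](C)(C)C(C)(C)C)/C=C
F3 | step 14 | trans-decalin 1β-carbaldehyde | CC(=O)O[C@H]1C[C@@]2(CO[Si](C)(C)C(C)(C)C)C(CO[Si](C)(C)C(C)(C)C)=CC[C@@H](C=O)[C@@H]2[C@@](C)(CCO[Si](C)(C)C(C)(C)C)[C@@H]1C
F4 | step 14 | trans-decalin 1β-carboxylic acid | CC(=O)O[C@H]1C[C@@]2(CO[Si](C)(C)C(C)(C)C)C(CO[Si](C)(C)C(C)(C)C)=CC[C@@H](C(=O)O)[C@@H]2[C@@](C)(CCO[Si](C)(C)C(C)(C)C)[C@@H]1C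
F5 | step 14 | trans-decalin 1β-carboxamide | CC(=O)O[C@H]1C[C@@]2(CO[Si](C)(C)C(C)(C)C)C(CO[Si](C)(C)C(C)(C)C)=CC[C@@H](C(N)=O)[C@@H]2[C@@](C)(CCO[Si](C)(C)C(C)(C)C)[C@@H]1C
F6 | step 15 | 3β,4β-epoxide | CC(=O)O[C@H]1C[C@@]2(CO[Si](C)(C)C(C)(C)C)[C@@]3(CO[Si](C)(C)C(C)(C)C)O[C@H]3C[C@@H](c3nc(C)co3)[C@@H]2[C@@](C)(CCO[Si](C)(C)C(C)(C)C)[C@@H]1C
F7 | step 15 | 3α-phenylseleno-4β-ol | CC(=O)O[C@H]1C[C@@]2(CO[Si](C)(C)C(C)(C)C)[C@](O)(CO[Si](C)(C)C(C)(C)C)[C@H]([Se]c3ccccc3)C[C@@H](c3nc(C)co3)[C@@H]2[C@@](C)(CCO[Si](C)(C)C(C)(C)C)[C@@H]1C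
F8 | step 15 | Δ2-4β-tertiary allylic alcohol | CC(=O)O[C@H]1C[C@@]2(CO[Si](C)(C)C(C)(C)C)[C@](O)(CO[Si](C)(C)C(C)(C)C)C=C[C@@H](c3nc(C)co3)[C@@H]2[C@@](C)(CCO[Si](C)(C)C(C)(C)C)[C@@H]1C
F9 | step 22 | C-silylated propargylic alcohol | CC(=O)O[C@H]1C[C@@]23COC(=O)C2=C[C@H](O[Si](C(C)C)(C(C)C)C(C)C)[C@@H](c4nc(C)co4)[C@@H]3[C@@](C)(CC(O)C#C[Si](C)(C)C)[C@@H]1C
F10 | step 22 | C-silylated ynone | CC(=O)O[C@H]1C[C@@]23COC(=O)C2=C[C@H](O[Si](C(C)C)(C(C)C)C(C)C)[C@@H](c4nc(C)co4)[C@@H]3[C@@](C)(CC(=O)C#C[Si](C)(C)C)[C@@H]1C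
F11 | step 22 | 4-(trimethylsilyl)furan | CC(=O)O[C@H]1C[C@@]23COC(=O)C2=C[C@H](O[Si](C(C)C)(C(C)C)C(C)C)[C@H]2c4occ([Si](C)(C)C)c4C(=O)C[C@@](C)([C@@H]1C)[C@@H]23
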